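All constants come from no measurement; the flask was simulated.

If a weak equilibrium leans on a reagent that is dying in the flask, I follow one ratio and leave the curves alone.

    starting material + partner ⇌ target (K1 = 5.7 M⁻¹, k1 = 0.0081 M⁻¹ s⁻¹, Ea1 = 64.0 kJ mol⁻¹, ΔH1 = −73.0 kJ mol⁻¹)
    second substrate + partner ⇌ second product (K2 = 780 M⁻¹, k2 = 0.26 M⁻¹ s⁻¹, Ea2 = 46.0 kJ mol⁻¹, ΔH2 = −10.0 kJ mol⁻¹)
    partner → decomposed reagent (k3 = 8.9 × 10⁻⁴ s⁻¹, Ea3 = 88.0 kJ mol⁻¹)
    (constants at 40 °C)

- Sunday's: starting material 0.25 M; partner 0.250 M; second substrate 0.0500 M; temperature 40 °C; time 15 min
- Friday's: starting material 0.25 M; partner 0.250 M; second substrate 0.0500 M; temperature 50 °C; time 15 min

* which of these there is most of at the end, counted by the starting material in it, Sunday's (starting material / target)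
* which of these there is most of at the end, counted by the starting material in it, Friday's (starting material / target)
* final amount of the leader among these, as a percentage of the starting material charged, in Sunday's
* final amount of the leader among these, as a percentage of the starting material charged, in Friday's

- all constants are for 40 °C and move with temperature by the activation energies and enthalpies

I called H the first step's equilibrium constant K times the free partner. Once that step has balanced (a quasi-equilibrium), H is target over starting material, and starting material holds the fraction 1/(1+H). I worked in powers of ten, so that each process added one term to the exponent of H. On Sunday's, the half-life of starting material by the forward rate of the first step, with the partner as charged, was 5.7 min, shorter than the 15 min allowed, so I let the step balance.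

Main step only, partner as charged:
exponent 0.154

Second substrate added. On Sunday's, its forward half-life with the partner as charged, 0.18 min, was far shorter than that of starting material, so I took its whole charge off the partner:
term −0.0969, exponent 0.0571

Decomposition added, with the partner falling exponentially over the run:
term −0.348, exponent −0.291

This last term was larger in size than the second substrate's, and it turned the sign. So I reckoned Sunday's holding ratio at the end as H = 0.512, the first constant times the partner surviving the other two processes. It stood below 1, which in my reckoning put starting material ahead at 66.1 %.

For Friday's, the warmer bath moved the equilibrium constant and the decomposition constant: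
K = 2.39 M⁻¹, decomposition constant = 0.00253 s⁻¹
H = 0.0490, exponent −1.31

That put starting material on Friday's at 95.3 % in my reckoning. My reckoning stopped there, with the partner held in target still counted as free.

The forecast named starting material for Sunday's at 76 % (range 72 % to 80 %) and starting material for Friday's at 92.5 % (range 90 % to 95 %), reasoning that “the exothermic equilibrium is less favourable and partner decomposes faster”. We agreed on the leaders. My Sunday's figure stood below its range, and my Friday's figure stood above it.

The flask gave starting material at 73.1 % on Sunday's and starting material at 92.4 % on Friday's, both inside the forecast's ranges. Sunday's kept 22 % of its partner free at the end. Target over starting material read 0.369 on Sunday's, less than my H, and 0.0819 on Friday's, more than my H. The sign of the exponent still named both leaders.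

The neighbour of Sunday's charged with 0.62 M of partner, its other charges and time held, gave me H = 1.46, above 1, with starting material at 40.7 %. The computed flask had target in the lead and starting material at 44.3 %, so in that flask the forecast's leader lost.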